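**Plan**
Ring A is numbered C1 (C=O), C2 (C–N), C3 (=CH), C4 (tertiary carbinol carrying chain C7–C13), C5 (CHOH), C6 (CH2). The retrosynthesis cuts the C8–C9 bond of the triene, both amide C–N bonds, and in ring A the two bonds of C2 (C1–C2 and C2–C3).
Enabling feature: C2 is the only ring A carbon that bears nitrogen. Its neighbours, carbonyl carbon C1 and vinylic methine C3, can both be read as former aldehyde carbons. C2 plus N is therefore nitromethane, and C3–C4–C5–C6–C1 is a pentanedial released by cleaving the C=C bond of a cyclopentene.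
Forward: cyclopentenone is oxygenated at its C5, resolved, alkynylated and ketalised. Ozonolysis opens the five-membered ring, and a double Henry reaction closes it again, one carbon larger, as ring A.
Then NO2 becomes NH–acyl, the alkyne becomes an (E)-vinyl iodide, the C1 carbinol becomes the ketone, the C3 hydroxyl is eliminated and the acetonide is removed. A final Stille coupling attaches the stannyl dienamide that already carries the hydroxycyclopentenone (ring B).
Stereochemistry: C5 comes from a lipase resolution, C4 from acetylide attack anti to the C5 oxygen substituent (cis-diol), and the side-chain centre from (R)-2-methylhexanoic acid. Alkene geometry comes from stabilised ylides, hydrostannation and stereoretentive coupling. The C1–C3 centres made in the key step are erased later.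

Key step: step 6

Assumption: the lipase of step 2 is taken to hydrolyse the (R)-acetate faster, as the empirical size rule for lipases and the behaviour of related α′-acetoxy enones suggest; (R)-2-methylhexanoic acid is taken as a purchasable single enantiomer.

**Ring A core**

Step 1
Reactants: 1 cyclopent-2-en-1-one
Product: 2 (±)-5-acetoxycyclopent-2-en-1-one
Conditions: Mn(OAc)3·2H2O (2.5 equiv), benzene/AcOH 10:1, reflux, azeotropic removal of water
Reagents that add atoms: manganese triacetate, CC(=O)[O-].CC(=O)[O-].CC(=O)[O-].[Mn+3]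
Why: Manganese triacetate α′-acetoxylation of an enone: the enone can enolise only toward C5, so the manganese enolate is oxidised and captures acetate there, giving the racemic α′-acetate.

Step 2
Reactants: 2 (±)-5-acetoxycyclopent-2-en-1-one
Product: 3 (R)-5-hydroxycyclopent-2-en-1-one
Conditions: Burkholderia cepacia lipase, pH 7 phosphate buffer/MTBE, 25 °C, stopped near 40% conversion; chromatographic separation from the remaining acetate
Reagents that add atoms: none
Why: Lipase-catalysed kinetic resolution by enantioselective ester hydrolysis, precedented for α′-acetoxy enones, should release the (R)-alcohol at neutral pH, which sets the future C5 and keeps the enolisable α-ketol from tautomerising.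

Step 3
Reactants: 3 (R)-5-hydroxycyclopent-2-en-1-one
Product: 4 (R)-5-[(2-methoxypropan-2-yl)oxy]cyclopent-2-en-1-one
Conditions: 2-methoxypropene (3 equiv), PPTS (2 mol %), CH2Cl2, 0 °C; Et3N quench
Reagents that add atoms: 2-methoxypropene, COC(C)=C
Why: Acid-catalysed addition of the alcohol to an enol ether (mixed-ketal protection) runs under almost neutral catalysis, so C5 is not enolised, and it installs a bulky, base-stable group that already contains the acetonide carbon.

Step 4
Reactants: 4 (R)-5-[(2-methoxypropan-2-yl)oxy]cyclopent-2-en-1-one; 5 (triisopropylsilyl)acetylene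
Product: 7 acetonide of (1R,2R)-2-[(triisopropylsilyl)ethynyl]cyclopent-3-ene-1,2-diol (cis-fused bicycle), via tertiary carbinol 6 (not isolated)
Conditions: 5, n-BuLi, THF, −78 °C; then 4, −78 °C; H2O quench and extraction; crude 6, PPTS (5 mol %), 4 Å molecular sieves, CH2Cl2, 0 °C → rt
Reagents that add atoms: none
Why: 1,2-Addition of a lithium acetylide to the enone carbonyl takes place on the ring face opposite the bulky C5 ketal ether, which sets C4 with its hydroxyl cis to the C5 oxygen, and intramolecular acid-catalysed transketalisation then expels methanol and closes the cis-fused dioxolane.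

Step 5
Reactants: 7 acetonide of (1R,2R)-2-[(triisopropylsilyl)ethynyl]cyclopent-3-ene-1,2-diol
Product: 9 (4R,5R)-2,2-dimethyl-5-(2-oxoethyl)-4-[(triisopropylsilyl)ethynyl]-1,3-dioxolane-4-carbaldehyde (the C3/C1 dialdehyde), via secondary ozonide 8 (not isolated)
Conditions: O3, CH2Cl2, −78 °C (Sudan red 7B end point); Me2S, −78 °C → rt; used without chromatography
Reagents that add atoms: ozone, [O-][O+]=O
Why: Ozonolysis with reductive work-up cleaves the strained, electron-richer ring alkene well before the hindered silyl alkyne reacts, and it leaves C4 and C5 untouched while turning the two alkene carbons into the C3 and C1 aldehydes.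

Step 6
Reactants: 9 C3/C1 dialdehyde; 10 nitromethane
Product: 13 ring A 2-nitro-1,3-diol (4S,5R; C4/C5 acetonide; C4 TIPS-ethynyl; epimer mixture at C1–C3), via open-chain nitroaldol 11 (not isolated), via cyclic sodium nitronate 12 (not isolated)
Conditions: 10 (1.05 equiv), NaOMe (1.05 equiv), MeOH, 0 °C; slow addition of 9 (final 0.02 M), 0 °C → rt; AcOH (1.1 equiv), 0 °C
Reagents that add atoms: sodium methoxide, C[O-].[Na+] (sodium stays only in 12)
Why: Sodium methanenitronate adds to the unhindered C1 aldehyde to give 11, proton transfer regenerates a nitronate on the same carbon, and this carbon attacks the C3 aldehyde, so that C2 and its nitrogen are inserted between C1 and C3 with formation of the C1–C2 and C2–C3 bonds. The closest known reaction type is the double Henry (nitroaldol) cyclisation of 1,5-dialdehydes with nitromethane, the standard entry to 3-nitro sugars and nitrocyclitols. Ring A closes in a 6-exo-trig mode, the nitronate carbon attacking an aldehyde C=O that lies outside the forming ring. C1, C2 and C3 are new stereocentres formed under reversible, thermodynamic conditions (C2 only on protonation of 12) and need no controlling element, since all three become sp2 in steps 14 and 15, whereas quaternary C4 cannot epimerise and C5 is not acidic. The step needs cyclisation to win over chain growth and double addition, which is secured by one equivalent of nitromethane, high dilution, the intramolecular second addition and the final deprotonation of the more acidic secondary nitroalkane to 12 as the thermodynamic sink. It also needs the C5 oxygen to stay, which is secured because the medium is no more basic than a nitronate, the enolisable C1 aldehyde is the first to be consumed and a ketal alkoxide is a poor leaving group, while the TIPS alkyne resists methoxide.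

Step 7
Reactants: 13 ring A 2-nitro-1,3-diol
Product: 14 ring A 2-amino-1,3-diol (4S,5R; acetonide and TIPS-alkyne retained; epimer mixture at C1–C3)
Conditions: activated Zn dust (excess), AcOH/THF 1:1, 0 °C → rt; filtration, aq. NaHCO3 work-up
Reagents that add atoms: none
Why: Dissolving-metal reduction of an aliphatic nitro group with zinc in acetic acid works in acidic medium, where the β-nitro alcohol cannot undergo retro-Henry cleavage, and unlike catalytic hydrogenation it spares the alkyne.

**Side-chain acid**

Step 8
Reactants: 15 (R)-2-methylhexanoic acid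
Product: 16 (R)-2-methylhexan-1-ol
Conditions: BH3·THF, THF, 0 °C → rt; aqueous quench
Reagents that add atoms: none
Why: Borane reduction of a carboxylic acid proceeds through an acyloxyborane without enolisation, so the α-stereocentre is retained.

Step 9
Reactants: 16 (R)-2-methylhexan-1-ol; 17 ethyl 2-(triphenyl-λ5-phosphanylidene)propanoate
Product: 19 ethyl (2E,4R)-2,4-dimethyloct-2-enoate, via aldehyde 18 (not isolated)
Conditions: TEMPO (10 mol %), PhI(OAc)2 (1.1 equiv), CH2Cl2, rt; then 17 (2 equiv), rt → 40 °C
Reagents that add atoms: none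
Why: Oxoammonium (TEMPO) oxidation followed in the same flask by a Wittig olefination with a stabilised α-methyl ylide traps the epimerisable aldehyde at once and gives the (E)-trisubstituted enoate, as is usual for stabilised ylides.

Step 10
Reactants: 19 ethyl (2E,4R)-2,4-dimethyloct-2-enoate
Product: 20 (2E,4R)-2,4-dimethyloct-2-enoic acid
Conditions: LiOH·H2O, THF/MeOH/H2O, 50 °C; then 1 M HCl
Reagents that add atoms: lithium hydroxide, [Li+].[OH-]
Why: Ester saponification, in which the γ-stereocentre is not acidic enough to be touched by LiOH and the alkene stays in conjugation.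

**Elaboration of ring A**

Step 11
Reactants: 14 ring A 2-amino-1,3-diol; 20 (2E,4R)-2,4-dimethyloct-2-enoic acid
Product: 21 ring A 2-[(2E,4R)-2,4-dimethyloct-2-enoylamino]-1,3-diol (4S,5R; acetonide; TIPS-alkyne; epimer mixture at C1–C3)
Conditions: EDC·HCl, HOBt, iPr2NEt, CH2Cl2, 0 °C → rt
Reagents that add atoms: none
Why: Carbodiimide/HOBt amide coupling acylates the primary amine much faster than the two secondary hydroxyls, so no hydroxyl protection is needed.

Step 12
Reactants: 21 TIPS-alkynyl amide diol
Product: 22 C4-ethynyl amide diol (4S,5R; acetonide; epimer mixture at C1–C3)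
Conditions: TBAF (1 M in THF), THF, 0 °C → rt
Reagents that add atoms: none
Why: Fluoride-induced protiodesilylation of the alkynylsilane is placed here because the molecule still lacks the base-sensitive β-alkoxy ketone.

Step 13
Reactants: 22 C4-ethynyl amide diol
Product: 24 C4-[(E)-2-iodoethenyl] amide diol (4S,5R; acetonide; epimer mixture at C1–C3), via vinylstannane 23 (not isolated)
Conditions: PdCl2(PPh3)2 (3 mol %), Bu3SnH (1.2 equiv), THF, 0 °C; then I2, 0 °C; aq. Na2S2O3/KF work-up
Reagents that add atoms: tributyltin hydride, CCCC[SnH](CCCC)CCCC (tin stays only in 23); iodine, II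
Why: Palladium-catalysed syn-hydrostannation puts tin on the terminal carbon because the propargylic carbon C4 is quaternary, and iododestannylation with retention gives the (E)-vinyl iodide, all before any enone is present that a palladium hydride could reduce.

Step 14
Reactants: 24 C4-[(E)-2-iodoethenyl] amide diol
Product: 25 2-acylamino-3-hydroxycyclohexanone (C1 ketone; C3 carbinol; 4S,5R; acetonide; epimers at C2 and C3)
Conditions: TEMPO (20 mol %), PhI(OAc)2 (1.2 equiv), CH2Cl2, rt
Reagents that add atoms: none
Why: TEMPO/PhI(OAc)2 oxidation is highly sensitive to crowding and to electron-withdrawing β-substituents, so the C1 carbinol next to a CH2 group should be oxidised while the C3 carbinol, neopentyl and flanked by the C4 oxygen, is left.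

Step 15
Reactants: 25 2-acylamino-3-hydroxycyclohexanone
Product: 27 2-acylaminocyclohex-2-enone acetonide (4R,5R; C4 (E)-2-iodoethenyl), via mesylate 26 (not isolated)
Conditions: MsCl (1.5 equiv), Et3N (4 equiv), CH2Cl2, 0 °C → rt
Reagents that add atoms: methanesulfonyl chloride, CS(=O)(=O)Cl (its atoms stay only in 26)
Why: Mesylation followed by E1cB elimination: C2–H is now α to the ketone, so triethylamine expels the C3 mesylate and forms the C2=C3 enamide-enone while the far poorer C5 ketal oxygen stays in place, and all epimers converge on one compound.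

Step 16
Reactants: 27 2-acylaminocyclohex-2-enone acetonide
Product: 28 (2E,4R)-N-[(3R,4R)-3,4-dihydroxy-3-[(E)-2-iodoethenyl]-6-oxocyclohex-1-en-1-yl]-2,4-dimethyloct-2-enamide (4R,5R in ring A numbering)
Conditions: TFA/H2O 9:1, CH2Cl2, 0 °C; cold aq. NaHCO3
Reagents that add atoms: none
Why: Acid-catalysed ketal hydrolysis, routine for acetonides of polyhydroxylated cyclohexenones, is carried out before the acid-sensitive triene is attached, and ionisation at C4 is disfavoured by the enone and the iodoalkene.

**Stannyl dienamide**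

Step 17
Reactants: 29 prop-2-yn-1-ol
Product: 30 (E)-3-(tributylstannyl)prop-2-en-1-ol
Conditions: Bu3SnH, AIBN (cat.), neat, 80 °C; chromatographic removal of minor isomers
Reagents that add atoms: tributyltin hydride, CCCC[SnH](CCCC)CCCC
Why: Radical hydrostannation of a terminal alkyne, in which reversible stannyl radical addition equilibrates the adducts toward the (E)-β-stannyl isomer.

Step 18
Reactants: 30 (E)-3-(tributylstannyl)prop-2-en-1-ol; 31 ethyl (triphenyl-λ5-phosphanylidene)acetate
Product: 33 ethyl (2E,4E)-5-(tributylstannyl)penta-2,4-dienoate, via stannyl enal 32 (not isolated)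
Conditions: activated MnO2 (10 equiv), 31 (1.3 equiv), CH2Cl2, rt
Reagents that add atoms: none
Why: Tandem MnO2 allylic oxidation/Wittig olefination traps the sensitive stannyl enal as it forms, the stabilised ylide giving the new (E)-alkene and leaving the (E)-vinylstannane unchanged.

Step 19
Reactants: 33 ethyl (2E,4E)-5-(tributylstannyl)penta-2,4-dienoate
Product: 34 (2E,4E)-5-(tributylstannyl)penta-2,4-dienoic acid
Conditions: LiOH·H2O, THF/MeOH/H2O, rt; 0.5 M HCl to pH 4, 0 °C
Reagents that add atoms: lithium hydroxide, [Li+].[OH-]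
Why: Ester saponification with gentle acidification, which the electron-poor dienylstannane should survive without protodestannylation.

Step 20
Reactants: 35 cyclopentane-1,3-dione
Product: 36 2-nitrocyclopentane-1,3-dione (enol form)
Conditions: fuming HNO3 (1.1 equiv), AcOH, 10 °C → rt
Reagents that add atoms: nitric acid, O[N+](=O)[O-]
Why: Electrophilic nitration of the enol of a cyclic 1,3-dione occurs at C2, its only nucleophilic carbon.

Step 21
Reactants: 36 2-nitrocyclopentane-1,3-dione
Product: 37 2-amino-3-hydroxycyclopent-2-en-1-one hydrochloride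
Conditions: H2 (1 atm), 10% Pd/C, HCl (1.1 equiv), MeOH, rt
Reagents that add atoms: hydrogen chloride, Cl
Why: Catalytic hydrogenation of the nitro group in the presence of HCl delivers the air-sensitive amino enol as its stable salt.

Step 22
Reactants: 34 (2E,4E)-5-(tributylstannyl)penta-2,4-dienoic acid; 37 2-amino-3-hydroxycyclopent-2-en-1-one hydrochloride
Product: 38 (2E,4E)-N-(2-hydroxy-5-oxocyclopent-1-en-1-yl)-5-(tributylstannyl)penta-2,4-dienamide
Conditions: EDC·HCl, HOBt, N-methylmorpholine, DMF, 0 °C → rt, argon
Reagents that add atoms: none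
Why: Carbodiimide/HOBt amide coupling under non-acidic conditions keeps the C–Sn bond, and any enol ester formed first should pass its acyl group to the neighbouring nitrogen by O→N acyl shift.

**Fragment union**

Step 23
Reactants: 28 ring A vinyl iodide diol; 38 stannyl dienamide
Product: 39 (2E,4E,6E)-7-[(1S,6R)-3-{[(2E,4R)-2,4-dimethyloct-2-enoyl]amino}-1,6-dihydroxy-4-oxocyclohex-2-en-1-yl]-N-(2-hydroxy-5-oxocyclopent-1-en-1-yl)hepta-2,4,6-trienamide (target)
Conditions: PdCl2(MeCN)2 (10 mol %), DMF, rt, dark, argon
Reagents that add atoms: none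
Why: Stille coupling, in which zerovalent palladium formed in situ inserts into the C–I bond and transmetalation and reductive elimination form C8–C9 with retention of both alkene geometries, runs under neutral conditions at room temperature that tolerate the free diol, the enone and the acidic enol.

**Compound list**
1 | cyclopent-2-en-1-one | O=C1C=CCC1 | starting material
2 | (±)-5-acetoxycyclopent-2-en-1-one | CC(=O)OC1CC=CC1=O | intermediate
3 | (R)-5-hydroxycyclopent-2-en-1-one | O=C1[C@H](O)CC=C1 | intermediate
4 | (R)-5-[(2-methoxypropan-2-yl)oxy]cyclopent-2-en-1-one | O=C1[C@H](OC(C)(C)OC)CC=C1 | intermediate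
5 | (triisopropylsilyl)acetylene | C#C[Si](C(C)C)(C(C)C)C(C)C | starting material
6 | (1R,5R)-5-[(2-methoxypropan-2-yl)oxy]-1-[(triisopropylsilyl)ethynyl]cyclopent-2-en-1-ol | C1=C[C@@](O)(C#C[Si](C(C)C)(C(C)C)C(C)C)[C@H](OC(C)(C)OC)C1 | intermediate
7 | acetonide of (1R,2R)-2-[(triisopropylsilyl)ethynyl]cyclopent-3-ene-1,2-diol | C1=C[C@@](OC(C)(C)O2)(C#C[Si](C(C)C)(C(C)C)C(C)C)[C@H]2C1 | intermediate
8 | secondary ozonide of 7 (trioxabicyclo[3.2.1]octane fused to the dioxolane) | C1(O3)OOC3[C@@](OC(C)(C)O2)(C#C[Si](C(C)C)(C(C)C)C(C)C)[C@H]2C1 | intermediate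
9 | (4R,5R)-2,2-dimethyl-5-(2-oxoethyl)-4-[(triisopropylsilyl)ethynyl]-1,3-dioxolane-4-carbaldehyde | O=C[C@@](OC(C)(C)O2)(C#C[Si](C(C)C)(C(C)C)C(C)C)[C@H]2CC=O | intermediate
10 | nitromethane | C[N+](=O)[O-] | starting material
11 | (4R,5R)-5-(2-hydroxy-3-nitropropyl)-2,2-dimethyl-4-[(triisopropylsilyl)ethynyl]-1,3-dioxolane-4-carbaldehyde (carbinol epimers) | O=C[C@@](OC(C)(C)O2)(C#C[Si](C(C)C)(C(C)C)C(C)C)[C@H]2CC(O)C[N+](=O)[O-] | intermediate
12 | sodium nitronate of 13 | [Na+].[O-][N+]([O-])=C1C(O)[C@@](OC(C)(C)O2)(C#C[Si](C(C)C)(C(C)C)C(C)C)[C@H]2CC1O | intermediate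
13 | (4S,5R)-4,5-O-isopropylidene-2-nitro-4-[(triisopropylsilyl)ethynyl]cyclohexane-1,3,4,5-tetrol (ring A numbering, epimers at C1–C3) | [O-][N+](=O)C1C(O)[C@@](OC(C)(C)O2)(C#C[Si](C(C)C)(C(C)C)C(C)C)[C@H]2CC1O | intermediate
14 | 2-amino analogue of 13 | NC1C(O)[C@@](OC(C)(C)O2)(C#C[Si](C(C)C)(C(C)C)C(C)C)[C@H]2CC1O | intermediate
15 | (R)-2-methylhexanoic acid | CCCC[C@@H](C)C(=O)O | starting material
16 | (R)-2-methylhexan-1-ol | CCCC[C@@H](C)CO | intermediate
17 | ethyl 2-(triphenyl-λ5-phosphanylidene)propanoate | CCOC(=O)C(C)=P(c1ccccc1)(c1ccccc1)c1ccccc1 | starting material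
18 | (R)-2-methylhexanal | CCCC[C@@H](C)C=O | intermediate
19 | ethyl (2E,4R)-2,4-dimethyloct-2-enoate | CCCC[C@@H](C)/C=C(\C)C(=O)OCC | intermediate
20 | (2E,4R)-2,4-dimethyloct-2-enoic acid | CCCC[C@@H](C)/C=C(\C)C(=O)O | intermediate
21 | N-acyl derivative of 14 (TIPS-alkynyl amide diol) | CCCC[C@@H](C)/C=C(\C)C(=O)NC1C(O)[C@@](OC(C)(C)O2)(C#C[Si](C(C)C)(C(C)C)C(C)C)[C@H]2CC1O | intermediate
22 | C4-ethynyl amide diol | CCCC[C@@H](C)/C=C(\C)C(=O)NC1C(O)[C@@](OC(C)(C)O2)(C#C)[C@H]2CC1O | intermediate
23 | C4-[(E)-2-(tributylstannyl)ethenyl] amide diol | CCCC[C@@H](C)/C=C(\C)C(=O)NC1C(O)[C@@](OC(C)(C)O2)(/C=C/[Sn](CCCC)(CCCC)CCCC)[C@H]2CC1O | intermediate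
24 | C4-[(E)-2-iodoethenyl] amide diol | CCCC[C@@H](C)/C=C(\C)C(=O)NC1C(O)[C@@](OC(C)(C)O2)(/C=C/I)[C@H]2CC1O | intermediate
25 | C1 ketone, C3 carbinol (2-acylamino-3-hydroxycyclohexanone acetonide) | CCCC[C@@H](C)/C=C(\C)C(=O)NC1C(O)[C@@](OC(C)(C)O2)(/C=C/I)[C@H]2CC1=O | intermediate
26 | C3 mesylate of 25 | CCCC[C@@H](C)/C=C(\C)C(=O)NC1C(OS(C)(=O)=O)[C@@](OC(C)(C)O2)(/C=C/I)[C@H]2CC1=O | intermediate
27 | 2-acylaminocyclohex-2-enone with C4/C5 acetonide and C4 (E)-2-iodoethenyl | CCCC[C@@H](C)/C=C(\C)C(=O)NC1=C[C@@](OC(C)(C)O2)(/C=C/I)[C@H]2CC1=O | intermediate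
28 | (2E,4R)-N-[(3R,4R)-3,4-dihydroxy-3-[(E)-2-iodoethenyl]-6-oxocyclohex-1-en-1-yl]-2,4-dimethyloct-2-enamide | CCCC[C@@H](C)/C=C(\C)C(=O)NC1=C[C@@](O)(/C=C/I)[C@H](O)CC1=O | intermediate
29 | prop-2-yn-1-ol | C#CCO | starting material
30 | (E)-3-(tributylstannyl)prop-2-en-1-ol | CCCC[Sn](CCCC)(CCCC)/C=C/CO | intermediate
31 | ethyl (triphenyl-λ5-phosphanylidene)acetate | CCOC(=O)C=P(c1ccccc1)(c1ccccc1)c1ccccc1 | starting material
32 | (E)-3-(tributylstannyl)prop-2-enal | CCCC[Sn](CCCC)(CCCC)/C=C/C=O | intermediate
33 | ethyl (2E,4E)-5-(tributylstannyl)penta-2,4-dienoate | CCCC[Sn](CCCC)(CCCC)/C=C/C=C/C(=O)OCC | intermediate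
34 | (2E,4E)-5-(tributylstannyl)penta-2,4-dienoic acid | CCCC[Sn](CCCC)(CCCC)/C=C/C=C/C(=O)O | intermediate
35 | cyclopentane-1,3-dione | O=C1CCC(=O)C1 | starting material
36 | 2-nitrocyclopentane-1,3-dione (enol form) | O=C1CCC(O)=C1[N+](=O)[O-] | intermediate
37 | 2-amino-3-hydroxycyclopent-2-en-1-one hydrochloride | Cl.NC1=C(O)CCC1=O | intermediate
38 | (2E,4E)-N-(2-hydroxy-5-oxocyclopent-1-en-1-yl)-5-(tributylstannyl)penta-2,4-dienamide | CCCC[Sn](CCCC)(CCCC)/C=C/C=C/C(=O)NC1=C(O)CCC1=O | intermediate
39 | (2E,4E,6E)-7-[(1S,6R)-3-{[(2E,4R)-2,4-dimethyloct-2-enoyl]amino}-1,6-dihydroxy-4-oxocyclohex-2-en-1-yl]-N-(2-hydroxy-5-oxocyclopent-1-en-1-yl)hepta-2,4,6-trienamide | CCCC[C@@H](C)/C=C(\C)C(=O)NC1=C[C@@](O)(/C=C/C=C/C=C/C(=O)NC2=C(O)CCC2=O)[C@H](O)CC1=O | target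

Remark: the C4 descriptor reads R in 6–9, 11 and 26–28, and S in 12–14, 21–25 and 39. This is only because the ranking of its substituents changes. The spatial arrangement set in step 4 is never altered, and C5 is R throughout.

**Totals**
Total step count: 23.
Longest linear sequence: 14 steps (steps 1–7, 11–16 and 23).

**Steps most likely to fail**

Step 6. Three processes threaten it. The C1 aldehyde may enolise and lose the C5 oxygen. Intermolecular addition may lead to chain growth. The reaction may also stall after the first addition because the C3 aldehyde is neopentyl.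
The fallback makes the two C–C bonds in separate operations.
- Setting out from 9, nitromethane is added to the C1 aldehyde alone under near-neutral Cu(OAc)2/TMEDA catalysis in EtOH, and 11 is isolated.
- Its carbinol is capped with TESCl/imidazole to give the triethylsilyl ether of the open-chain nitroaldol F1, which can no longer revert.
- Catalytic Et3N in MeCN then closes ring A by an intramolecular Henry reaction to the C1-O-triethylsilyl nitro alcohol F2.
- AcOH/THF/H2O removes the silyl group, and the route is rejoined at 13.

Step 14. The oxidant may discriminate poorly between the two secondary carbinols, or it may over-oxidise to the 1,3-dione. Either would consume material irreversibly.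
The fallback replaces the selective oxidation by a selective and correctable protection.
- Setting out from 24, TBSCl/imidazole silylates the unhindered C1 hydroxyl to the C1 silyl ether F3. Wrongly silylated material can be desilylated and recycled.
- Ac2O/DMAP acetylates the remaining C3 hydroxyl to the silyl ether acetate F4.
- HF·pyridine frees C1 to give the C3 acetate F5.
- Dess–Martin periodinane, which now has only one hydroxyl to act on, gives the β-acetoxy ketone F6.
- Et3N eliminates acetic acid, and the route is rejoined at 27.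

Step 2. The enzyme may distinguish the enantiomers poorly, because both flanks of the carbinol carbon are ring carbons of similar size. The free α-ketol may also tautomerise to the 1,2-dione enol, or racemise.
The fallback moves the resolution to a robust later alcohol, so the free hydroxy enone is never formed.
- Setting out from 2, excess lithium acetylide made from 5 is added at −78 °C, and K2CO3/MeOH cleaves the acetate to give the racemic cis-diol F7.
- Lipase-catalysed acylation with vinyl acetate should esterify the (1R)-carbinol, whose flanks (quaternary carbon against CH2) differ strongly. This gives the monoacetate F8, which is separated from the unreacted enantiomer.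
- K2CO3/MeOH gives the (1R,2R)-diol F9.
- 2-Methoxypropene/PPTS closes the acetonide, and the route is rejoined at 7.

**Further compounds**
F1 | step 6 | triethylsilyl ether of open-chain nitroaldol 11 | O=C[C@@](OC(C)(C)O2)(C#C[Si](C(C)C)(C(C)C)C(C)C)[C@H]2CC(O[Si](CC)(CC)CC)C[N+](=O)[O-]
F2 | step 6 | C1-O-triethylsilyl derivative of nitro diol 13 | [O-][N+](=O)C1C(O)[C@@](OC(C)(C)O2)(C#C[Si](C(C)C)(C(C)C)C(C)C)[C@H]2CC1O[Si](CC)(CC)CC
F3 | step 14 | C1-O-tert-butyldimethylsilyl ether of 24 | CCCC[C@@H](C)/C=C(\C)C(=O)NC1C(O)[C@@](OC(C)(C)O2)(/C=C/I)[C@H]2CC1O[Si](C)(C)C(C)(C)C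
F4 | step 14 | C1-O-tert-butyldimethylsilyl C3-O-acetyl derivative of 24 | CCCC[C@@H](C)/C=C(\C)C(=O)NC1C(OC(C)=O)[C@@](OC(C)(C)O2)(/C=C/I)[C@H]2CC1O[Si](C)(C)C(C)(C)C
F5 | step 14 | C3-O-acetyl derivative of 24 | CCCC[C@@H](C)/C=C(\C)C(=O)NC1C(OC(C)=O)[C@@](OC(C)(C)O2)(/C=C/I)[C@H]2CC1O
F6 | step 14 | C3-O-acetyl derivative of 25 (β-acetoxy ketone) | CCCC[C@@H](C)/C=C(\C)C(=O)NC1C(OC(C)=O)[C@@](OC(C)(C)O2)(/C=C/I)[C@H]2CC1=O
F7 | step 2 | (±)-cis-2-[(triisopropylsilyl)ethynyl]cyclopent-3-ene-1,2-diol (both enantiomers) | C1=C[C@@](O)(C#C[Si](C(C)C)(C(C)C)C(C)C)[C@H](O)C1.C1=C[C@](O)(C#C[Si](C(C)C)(C(C)C)C(C)C)[C@@H](O)C1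
F8 | step 2 | (1R,2R)-2-hydroxy-2-[(triisopropylsilyl)ethynyl]cyclopent-3-en-1-yl acetate | C1=C[C@@](O)(C#C[Si](C(C)C)(C(C)C)C(C)C)[C@H](OC(C)=O)C1
F9 | step 2 | (1R,2R)-2-[(triisopropylsilyl)ethynyl]cyclopent-3-ene-1,2-diol | C1=C[C@@](O)(C#C[Si](C(C)C)(C(C)C)C(C)C)[C@H](O)C1
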